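(The data were generated by integration for an exercise; noise was put on by code.)

The pitfall with a curve that levels off is to reckon in time, when the flask may be paying in Q. I test that reading here.

| setting | south | north | flask |
|---|---|---|---|
| Z | 10 mM | 15 mM | 20 mM |
| J | 10 mM | 15 mM | 20 mM |
| Q | 50 mM | 50 mM | 50.0 mM |
| remark | run made earlier | run made earlier |  |
| time |  |  | 12 h |

| run | time / h | Z / % | J / % | G / % |
|---|---|---|---|---|
| south | 0.417 | 33.8 | 40.0 | 17.1 |
| south | 1.00 | 29.6 | 32.5 | 21.5 |
| south | 2.00 | 24.7 | 26.5 | 25.0 |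
| south | 3.00 | 22.3 | 22.9 | 28.0 |
| south | 4.00 | 20.9 | 20.7 | 30.0 |
| south | 6.00 | 17.3 | 17.9 | 32.0 |
| south | 8.00 | 16.7 | 16.9 | 33.3 |
| north | 0.417 | 34.4 | 40.1 | 16.5 |
| north | 1.00 | 30.4 | 33.5 | 20.5 |
| north | 2.00 | 25.9 | 26.7 | 23.7 |
| north | 3.00 | 23.6 | 24.1 | 26.0 |
| north | 4.00 | 23.0 | 23.0 | 27.5 |
| north | 6.00 | 20.7 | 20.8 | 29.5 |
| north | 8.00 | 19.9 | 20.4 | 30.5 |

(scatter of a reading: 0.3 percentage points)

- part of the Z and J charged together that has reacted at 12 h
- excess of G over E in the product at 12 h
- excess of J over Z among what is left of the two at 12 h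

- Q is single-handed; Z and J are mirror images of each other, charged as a racemate, each of them at the stated concentration
- an excess is the difference of the two amounts in percent of their sum
- an excess is below zero if the other one leads
- the handed part of Q does not stay in what it makes, so the products of the two hands are mirror images too

Suppose Q is the limiting reagent, and that its rate into product follows the Z and J left while its rate of loss elsewhere does not. Dividing one rate by the other drops time: Q spent = product + w·ln(Z and J charged / Z and J left). Here w is the break-even level, the amount of Z and J together at which product takes half of the Q being spent.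

The last rows, taken as the end, give 33.7 mM in south and 35.3 mM in north, both charged with 50 mM of Q. I carry their mean, 34.5 mM.

In the flask, half reacted would cost 43.9 mM of the 50.0 mM of Q. One Newton step from there gives my own 55.6%. South's J minus Z falls from 6.2 percentage points at 0.417 h to 0.2 points at 8.00 h, so I expect the excess of J over Z near zero. With E taken by difference, south's G minus E reads 8 points at 0.417 h and 0.2 points at 8.00 h, so I expect the excess of G over E near zero too.

The forecast, a point below mine on c, gives 54.5%, 0.3% and 0.3%, on the ground that “Mirror-image pairs share one K, so equilibrium is racemic”.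

    Q + Z → G (k = 0.0170 M⁻¹ s⁻¹)
    Q + J → E (k = 9.90 × 10⁻⁴ M⁻¹ s⁻¹)
    Z ⇌ J (k = 8.20 × 10⁻⁴ s⁻¹)
    Q ⇌ X (K = 0.550, k = 3.90 × 10⁻⁴ s⁻¹)
    2 Q → D (k = 0.0120 M⁻¹ s⁻¹)
    G ⇌ E (k = 5.70 × 10⁻⁴ s⁻¹)

The flask gives 55.3%, with excesses of 0.0380% for G over E and 0.0317% for J over Z. At 12.0 h the flask holds 0.12% of its Q, less than the 45% of its Z. Its own break-even level reads 34.7 mM. The neighbour charged with 20 mM of Q reaches 33.4%, and there w reads 16.3 mM, half of the flask's level.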